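## The problem

Halimane numbering is used throughout: ring A is C1–C5 and C10, ring B is C5–C10, C11–C16 form the chain on C9, C17 is the methyl on C8, C18 (carboxyl) and C19 sit on C4, and C20 is the methyl on C9.

The target is a 1(10)-octalin: rings A and B share the C5–C10 bond, and C10 is part of the trisubstituted C1=C10 alkene. Quaternary C4 carries a free carboxylic acid. Quaternary C9 carries a methyl group and a chain that ends in an (E)-trisubstituted allylic propionate. Four stereocentres have to be set. C4 and C5 are neighbours in ring A, C8 and C9 are neighbours in ring B, and the two pairs are separated by the sp2 carbon C10. Inside each pair one centre can control the other (a C8 methyl can steer alkylation at C9; a concerted ring closure can fix C4 against C5). No bond relays configuration between the pairs, so their mutual relation is the central stereochemical problem. Three groups are fragile: the C1=C10 alkene can migrate under acid, the allylic propionate ionises and is cleaved by bases and nucleophiles, and the neopentylic C18 ester resists hydrolysis. The acid therefore has to be freed before the propionate is put on, and the propionate comes last. The feature that opens the route is ring A itself. It holds the C1=C10 alkene and the C4–C5 bond between the quaternary ester carbon and the ring-fusion methine. That is the σ bond formed when a triene C5=C10–C1=C2–C3=C4 closes, with C5=C10 supplied by a ring B cyclohexene that already carries C8 and C9.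

## Retrosynthesis

**Propionate and acid (21 ⇒ 20 ⇒ 19).** The C15–O acyl bond is cut last and the O–CH3 bond of the C18 ester just before it. The reverse order is excluded, because the dependable way to free an ester on quaternary C4 is nucleophilic attack on its O-methyl group, and such a nucleophile would also displace an allylic carboxylate. Hydroxy ester 19 differs from the target only in these two acyl groups. The forward steps must dealkylate the ester without touching C1=C10 or C13=C14, and acylate the primary alcohol without permanently engaging the hindered acid.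

**Side chain (19 ⇒ 17 ⇒ 16 ⇒ 15).** In 19 the C13–C16 and C14–C15 bonds are cut together, which leads to terminal alkyne 17. Syn methylmetalation of an alkyne fixes the (13E) geometry by mechanism, whereas the neighbouring cut at C13=C14 (olefination of a methyl ketone) gives E/Z mixtures. Alkyne 17 comes from aldehyde 16 by a one-carbon homologation (C13–C14), and 16 from primary alcohol 15. Alcohol 15 holds all four stereocentres and has a three-carbon chain in place of the six-carbon one. The forward steps must work beside a methyl ester, which is safe because it is neopentylic, and beside the trisubstituted ring alkene.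

**Ring A unsaturation (15 ⇒ 14).** Adding a C2=C3 double bond to 15 gives the 1(10),2-diene 14, the cyclohexadiene that an electrocyclic closure produces. This costs one forward step: a reduction that takes the cis-disubstituted C2=C3 bond and leaves the trisubstituted C1=C10 bond.

**Ring A (14 ⇒ 13), the key disconnection.** The C4–C5 bond is cut. Ring A opens to triene 13, in which C5=C10 is the alkene of a ring B cyclohexene and C1=C2–C3=C4 is a (2Z,4Z)-dienoate arm.
- Against cutting C4–C5 together with C2–C3 (a bimolecular cycloaddition at a diene crowded by C9), this cut is unimolecular.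
- Against cutting ring B bonds (which leaves C4 unsolved), it delivers quaternary C4 with ester and methyl already differentiated and fixes C4 against C5 by orbital symmetry.
- The precursor has one ring and two stereocentres instead of two rings and four.
- The forward reaction needs the ester and H5 both inside the triene, which is a matter of alkene geometry. It also needs closure on the face of C5 anti to the C9 chain, which is a matter of torquoselectivity and is the weak point of the plan.

**Dienoate arm (13 ⇒ 12 ⇒ 10 + 11; 10 ⇒ 9 ⇒ 7 + 8).** The (4Z) alkene is traced to the alkyne of enynoate 12, so that its geometry comes from a cis-selective semireduction done just before heating. The C3=C4 bond of 12 is cut to ynal 10 and phosphonate 11. A Z-selective olefination sets the (2Z) geometry on which the C4 configuration depends, and any E isomer can be removed at this stable stage. Ynal 10 is the oxidation product of enynol 9, whose C10–C1 bond is cut to enol triflate 7 and propargyl alcohol 8. Building the arm in three short steps from an alkyne is preferred to coupling a preformed (Z,Z)-dienyl metal, which needs its own synthesis and is kept as a fallback.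

**Ring B functional groups (7 ⇒ 6 ⇒ 5).** The chain hydroxyl of 7 goes back to the allyl group of 6 (C13–O bond), and the enol triflate of 6 to ketone 5. Enolisation of 5 can only go toward C5 because C9 is quaternary. Hydroborating at the triflate stage has two benefits. The primary alcohol never needs a protecting group, since every step up to 15 tolerates it. The allyl group, which forms a 1,5-diene with C5=C10 and could undergo Cope rearrangement on heating, is gone well before step 8.

**Stereogenic pair C8/C9 (5 ⇒ 1 + 2).** The C8–C17 and C9–C11 bonds are cut, leading to enone 1, a methyl nucleophile and allyl bromide 2. Catalytic asymmetric conjugate addition fixes C8 and the enantiomeric series. The enolate is then allylated anti to the new methyl group, which gives the cis relation of the C8 and C9 methyls. Two adjacent centres, one quaternary, are set in one operation from commercial materials.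

## Roads not taken

**Alternative 1:** intramolecular Diels–Alder reaction that builds both rings.
- Cut: C8–C9 and C5–C10.
- Forward key step: acyclic trienone A1 cyclises under a chiral Lewis acid; its (E,E)-diene C5=C6–C7=C8 adds to the tethered (E)-enone C9=C10 to give the cis-fused 1-oxo-6-octalin diester A2.
- Merits: two rings and the C5/C8/C9 relation arise in one step from a chain made of simple pieces. The C8/C9 relation follows from two alkene geometries, and the absolute sense is under catalyst control.
- Weak points for this target:
  - The dienophile is a β,β-disubstituted enone that must create quaternary C9, a poorly reactive case for a catalysed cycloaddition.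
  - A2 carries a geminal diester at C4. C4 is therefore not a stereocentre after the key step, and the two ester groups would later have to be told apart, one reduced to methyl and one kept.
  - The C1 ketone has to be turned into the C1=C10 alkene regioselectively, C6=C7 has to be reduced beside it, and the C9 chain is one carbon short.
- Comparison: this road is better in rings formed per step and in control of the ring B stereocentres against C5, which is where the chosen plan is weakest. The chosen plan sets against it a key step that delivers C4 with acid and methyl already differentiated and cis to H5, and a product one reduction away from the target ring system. A2 would need a long series of corrections at C1, C4 and C6=C7.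

**Alternative 2:** directed cyclopropanation and fragmentation to install the C9 methyl.
- Cut: C9–C20, with C10–C20 as a temporary bond.
- Forward key step: the Δ9(10)-octalin C1 alcohol A3 undergoes hydroxyl-directed Simmons–Smith cyclopropanation of its tetrasubstituted alkene to give the 9,10-methano decalin A4. Later cleavage of C10–C20 from a C1 radical or cation would leave C20 as the C9 methyl and place the alkene at C1=C10.
- Merits: directed cyclopropanation is dependable even on tetrasubstituted alkenes. It fixes C9 relative to the C1 carbinol and so to ring A, the very relation that the chosen plan leaves to a modest torquoselectivity.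
- Weak points for this target:
  - It is a tactic for one methyl group and builds no ring. A3 must already contain C4, C5, C8 and a C1 carbinol of defined configuration, and making it is at least as long as the whole chosen route to 14.
  - The fragmentation must break C10–C20 and not C9–C10 (ring expansion) and must end in hydrogen delivery to C20.
  - Several extra redox steps at C1 are needed.
- Comparison: this road is better in reliability of the C9/ring A relation and clearly worse in step count and convergence. The chosen plan answers with a route in which every C–C bond-forming step also builds the skeleton.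

**Alternative 3:** convergent Diels–Alder annulation of ring A.
- Cut: C4–C5 and C2–C3.
- Forward key step: the ring B diene A5 (obtainable by vinylation of 6) and methacrolein A6 combine under a chiral Lewis acid to give the 9-allyl 1(10)-octalin aldehyde A7.
- Merits: the C1=C10 alkene appears directly and no extra alkene is formed, so the alkyne chemistry, the semireduction and the diimide step all fall away. An exo-selective addition of A6 puts the formyl group cis to H5. The catalyst can impose the facial sense at C5 instead of leaving it to the substrate. The route would be some two to four steps shorter.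
- Weak points for this target:
  - A5 is a semicyclic diene whose s-cis conformer is crowded by quaternary C9, so a bimolecular reaction is expected to be slow.
  - Regiochemistry rests on opposing directing effects of the two diene substituents.
  - The exo preference and the catalyst's facial preference must both hold on a diene class on which such catalysts are little tested.
  - The aldehyde has to be oxidised afterwards.
- Comparison: if the catalyst dominates, this road is shorter and better controlled in exactly the respect in which the chosen plan is weakest. The chosen plan sets against it a unimolecular closure that does not depend on the reactivity of a hindered diene. Its C4/C5 relation is fixed by two separately secured alkene geometries, with no regiochemical or endo/exo question. Because both roads pass through 6, this alternative is kept as the fallback for the key step.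

Key step: step 8

Assumption: the antipode of the phosphoramidite ligand in step 1 is the one that delivers methyl to give the (3R) enolate 3; should the sense of induction prove opposite, the mirror-image ligand is used and nothing else changes.

## Route

Step 1
Reactants: 1 2-methylcyclohex-2-en-1-one; 2 allyl bromide
Product: 5 (2S,3R)-2,3-dimethyl-2-(prop-2-en-1-yl)cyclohexan-1-one, via dimethylaluminium enolate 3 (not isolated), via lithium trimethylaluminate enolate 4 (not isolated)
Conditions: Me3Al, copper thiophene-2-carboxylate (CuO2C-C4H3S, cat.), BINOL-derived phosphoramidite with a bis(1-phenylethyl)amino group (cat.), Et2O, −30 °C; then MeLi, THF, −30 → 0 °C; then allyl bromide, DMPU, 0 °C → rt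
Reagents that add atoms: trimethylaluminium C[Al](C)C
Why: Copper-catalysed asymmetric conjugate addition of methyl sets C8; the aluminium enolate is too unreactive to alkylate, so MeLi converts it into the aluminate, which is C-allylated anti to the new C8 methyl, leaving the C8 and C9 methyls cis (conjugate addition–enolate alkylation).

Step 2
Reactants: 5 (2S,3R)-2,3-dimethyl-2-(prop-2-en-1-yl)cyclohexan-1-one
Product: 6 (5R,6S)-5,6-dimethyl-6-(prop-2-en-1-yl)cyclohex-1-en-1-yl trifluoromethanesulfonate
Conditions: KN(SiMe3)2, THF, −78 °C; then PhNTf2, −78 → 0 °C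
Reagents that add atoms: N-phenylbis(trifluoromethanesulfonimide) O=S(=O)(N(c1ccccc1)S(=O)(=O)C(F)(F)F)C(F)(F)F
Why: C9 is quaternary, so the base can only remove a C5 hydrogen and the enolate is trapped on oxygen; regiospecific enol triflate formation that does not touch C8 or C9.

Step 3
Reactants: 6 (5R,6S)-5,6-dimethyl-6-(prop-2-en-1-yl)cyclohex-1-en-1-yl trifluoromethanesulfonate
Product: 7 (5R,6S)-6-(3-hydroxypropyl)-5,6-dimethylcyclohex-1-en-1-yl trifluoromethanesulfonate
Conditions: 9-BBN, THF, 0 °C → rt; then NaBO3·4H2O, H2O, rt
Reagents that add atoms: sodium perborate tetrahydrate [Na+].[Na+].O[B-]1(O)OO[B-](O)(O)OO1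
Why: 9-BBN adds to the monosubstituted alkene with anti-Markovnikov selectivity and ignores the electron-poor trisubstituted enol triflate, and mild perborate oxidation gives the primary alcohol (hydroboration–oxidation). Saturating the allyl group here also removes the C5=C10–C9–C11–C12=C13 1,5-diene that could undergo Cope rearrangement at the temperature of step 8.

Step 4
Reactants: 7 (5R,6S)-6-(3-hydroxypropyl)-5,6-dimethylcyclohex-1-en-1-yl trifluoromethanesulfonate; 8 propargyl alcohol
Product: 9 3-[(5R,6S)-6-(3-hydroxypropyl)-5,6-dimethylcyclohex-1-en-1-yl]prop-2-yn-1-ol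
Conditions: Pd(PPh3)2Cl2 (cat.), CuI (cat.), i-Pr2NH, THF (degassed), rt
Reagents that add atoms: none
Why: Sonogashira coupling of an enol triflate with a terminal alkyne forms the C10–C1 bond under mild conditions that tolerate both free hydroxyls; 2,2-disubstituted cyclohexenyl triflates are competent partners.

Step 5
Reactants: 9 3-[(5R,6S)-6-(3-hydroxypropyl)-5,6-dimethylcyclohex-1-en-1-yl]prop-2-yn-1-ol
Product: 10 3-[(5R,6S)-6-(3-hydroxypropyl)-5,6-dimethylcyclohex-1-en-1-yl]prop-2-ynal
Conditions: activated MnO2, CH2Cl2, rt
Reagents that add atoms: none
Why: MnO2 oxidises activated (propargylic) alcohols far faster than saturated primary ones, so only C3 becomes the aldehyde and the C13 hydroxyl needs no protection (chemoselective propargylic oxidation).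

Step 6
Reactants: 10 3-[(5R,6S)-6-(3-hydroxypropyl)-5,6-dimethylcyclohex-1-en-1-yl]prop-2-ynal; 11 methyl 2-[bis(2,2,2-trifluoroethoxy)phosphoryl]propanoate
Product: 12 methyl (2Z)-5-[(5R,6S)-6-(3-hydroxypropyl)-5,6-dimethylcyclohex-1-en-1-yl]-2-methylpent-2-en-4-ynoate
Conditions: KN(SiMe3)2, 18-crown-6, THF, −78 °C
Reagents that add atoms: none
Why: Still–Gennari olefination: the bis(trifluoroethyl) phosphonate anion adds irreversibly and eliminates fast, giving the trisubstituted (Z)-enoate with the ester cis to C2, the geometry that later places CO2Me inside the triene; the stabilised anion is not basic enough to deprotonate the primary alcohol.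

Step 7
Reactants: 12 methyl (2Z)-5-[(5R,6S)-6-(3-hydroxypropyl)-5,6-dimethylcyclohex-1-en-1-yl]-2-methylpent-2-en-4-ynoate
Product: 13 methyl (2Z,4Z)-5-[(5R,6S)-6-(3-hydroxypropyl)-5,6-dimethylcyclohex-1-en-1-yl]-2-methylpenta-2,4-dienoate
Conditions: Zn dust activated with Cu(OAc)2 and AgNO3, MeOH/H2O, rt, dark
Reagents that add atoms: none
Why: Boland reduction: zinc activated with copper and silver delivers two hydrogens cis to a conjugated alkyne and stops at the alkene, so C1=C2 is formed (Z) without touching the enoate or the ring alkene; the triene is kept cold and carried on at once.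

Step 8
Reactants: 13 methyl (2Z,4Z)-5-[(5R,6S)-6-(3-hydroxypropyl)-5,6-dimethylcyclohex-1-en-1-yl]-2-methylpenta-2,4-dienoate
Product: 14 methyl (1S,5S,6R,8aS)-5-(3-hydroxypropyl)-1,5,6-trimethyl-1,5,6,7,8,8a-hexahydronaphthalene-1-carboxylate
Conditions: toluene (degassed), 2,6-di-tert-butyl-4-methylphenol (cat.), sealed tube, 150 °C
Reagents that add atoms: none
Why: On heating, the triene C5=C10–C1=C2–C3=C4 reaches its helical s-cis,Z,s-cis conformer and the termini C4 and C5 bond in a concerted, thermally allowed six-electron electrocyclization; the closest known reaction type is the thermal closure of (Z)-hexatrienes made by alkyne semireduction, including the previtamin D to pyrocalciferol closure and closures that create quaternary carbons. Ring A closes in the disrotatory mode through formation of the C4–C5 σ bond, which leaves the C10=C1–C2=C3 diene. C4 and C5 are set as a pair by orbital symmetry and alkene geometry: H5 is the inside group at C5 because ring B holds C6 trans to C1, the ester is the inside group at C4 because of the (2Z) geometry, and disrotation turns both inside groups to the same face, so CO2Me and H5 end cis as in the target. The selectivity needed beyond this is torquoselectivity: C4 must bond to the face of C5 anti to the C9 chain. That mode lets ring B develop the chair in which the hydroxypropyl chain and the C8 methyl are trans-diaxial and the small C9 methyl lies in the ring plane beside H1, whereas the other mode must wedge the chain into that in-plane position between the equatorial C8 methyl and H1, where it has no unstrained rotamer. The preference is expected to be modest, so the minor diastereomer is to be removed by chromatography here or after step 9. Neither terminus has an allylic hydrogen inside, so 1,7-hydrogen shifts cannot compete, and the saturated C9 chain excludes a Cope rearrangement; the inside ester raises the barrier, which is why 150 °C and degassed, radical-free conditions are chosen.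

Step 9
Reactants: 14 methyl (1S,5S,6R,8aS)-5-(3-hydroxypropyl)-1,5,6-trimethyl-1,5,6,7,8,8a-hexahydronaphthalene-1-carboxylate
Product: 15 methyl (1S,5S,6R,8aS)-5-(3-hydroxypropyl)-1,5,6-trimethyl-1,2,3,5,6,7,8,8a-octahydronaphthalene-1-carboxylate
Conditions: 2-nitrobenzenesulfonyl hydrazide, Et3N, CH2Cl2, rt
Reagents that add atoms: none
Why: Diimide, generated from the sulfonyl hydrazide, transfers H2 by a concerted syn process whose rate falls steeply with alkene substitution: the cis-disubstituted C2=C3 bond is reduced, the trisubstituted C1=C10 bond next to quaternary C9 is not, and no metal is present that could move the remaining alkene.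

Step 10
Reactants: 15 methyl (1S,5S,6R,8aS)-5-(3-hydroxypropyl)-1,5,6-trimethyl-1,2,3,5,6,7,8,8a-octahydronaphthalene-1-carboxylate
Product: 16 methyl (1S,5S,6R,8aS)-1,5,6-trimethyl-5-(3-oxopropyl)-1,2,3,5,6,7,8,8a-octahydronaphthalene-1-carboxylate
Conditions: Dess–Martin periodinane, NaHCO3, CH2Cl2, rt
Reagents that add atoms: none
Why: Dess–Martin oxidation takes the primary alcohol to the aldehyde under buffered, non-acidic conditions that leave the C1=C10 alkene and the ester alone.

Step 11
Reactants: 16 methyl (1S,5S,6R,8aS)-1,5,6-trimethyl-5-(3-oxopropyl)-1,2,3,5,6,7,8,8a-octahydronaphthalene-1-carboxylate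
Product: 17 methyl (1S,5S,6R,8aS)-5-(but-3-yn-1-yl)-1,5,6-trimethyl-1,2,3,5,6,7,8,8a-octahydronaphthalene-1-carboxylate
Conditions: dimethyl (1-diazo-2-oxopropyl)phosphonate, K2CO3, MeOH, 0 °C → rt
Reagents that add atoms: dimethyl (1-diazo-2-oxopropyl)phosphonate COP(=O)(OC)C(=[N+]=[N-])C(C)=O
Why: Seyferth–Gilbert homologation with the Ohira–Bestmann reagent: methanolysis releases the diazomethylphosphonate anion, which converts the aldehyde into the terminal alkyne and adds C14; K2CO3 in methanol cannot harm a methyl ester on a quaternary carbon.

Step 12
Reactants: 17 methyl (1S,5S,6R,8aS)-5-(but-3-yn-1-yl)-1,5,6-trimethyl-1,2,3,5,6,7,8,8a-octahydronaphthalene-1-carboxylate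
Product: 19 methyl (1S,5S,6R,8aS)-5-[(3E)-5-hydroxy-3-methylpent-3-en-1-yl]-1,5,6-trimethyl-1,2,3,5,6,7,8,8a-octahydronaphthalene-1-carboxylate, via alkenyldimethylalane 18 (not isolated)
Conditions: Me3Al, Cp2ZrCl2 (cat.), CH2Cl2, 0 °C → rt; then (CH2O)n, THF, 0 °C → rt
Reagents that add atoms: trimethylaluminium C[Al](C)C; formaldehyde (from paraformaldehyde) C=O
Why: Negishi zirconium-catalysed carboalumination adds CH3 and Al syn across the terminal alkyne with methyl on the internal carbon, and the alkenylalane adds to formaldehyde with retention, which gives the (13E) allylic alcohol. The neopentylic C18 ester is too hindered to be attacked by Me3Al at room temperature, and no alkyllithium activation is used.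

Step 13
Reactants: 19 methyl (1S,5S,6R,8aS)-5-[(3E)-5-hydroxy-3-methylpent-3-en-1-yl]-1,5,6-trimethyl-1,2,3,5,6,7,8,8a-octahydronaphthalene-1-carboxylate
Product: 20 (1S,5S,6R,8aS)-5-[(3E)-5-hydroxy-3-methylpent-3-en-1-yl]-1,5,6-trimethyl-1,2,3,5,6,7,8,8a-octahydronaphthalene-1-carboxylic acid
Conditions: EtSNa, DMF, 100 °C; then aq. HCl
Reagents that add atoms: none
Why: The ester carbonyl is shielded by quaternary C4, so the ester is cleaved by SN2 attack of ethanethiolate on the O-methyl group (nucleophilic demethylation of hindered methyl esters); the allylic alcohol and both alkenes are inert to thiolate, and acidification gives the acid.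

Step 14
Reactants: 20 (1S,5S,6R,8aS)-5-[(3E)-5-hydroxy-3-methylpent-3-en-1-yl]-1,5,6-trimethyl-1,2,3,5,6,7,8,8a-octahydronaphthalene-1-carboxylic acid
Product: 21 (1S,5S,6R,8aS)-1,5,6-trimethyl-5-[(3E)-3-methyl-5-(propanoyloxy)pent-3-en-1-yl]-1,2,3,5,6,7,8,8a-octahydronaphthalene-1-carboxylic acid
Conditions: (EtCO)2O, pyridine, 4-(dimethylamino)pyridine (cat.), CH2Cl2, 0 °C → rt; then aq. NaHCO3, THF
Reagents that add atoms: propanoic anhydride CCC(=O)OC(=O)CC
Why: Nucleophile-catalysed acylation of the primary allylic alcohol; any mixed anhydride formed at the hindered C18 carboxyl is hydrolysed back to the acid in the bicarbonate work-up, so the propionate is introduced last, after all basic and nucleophilic steps.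

## Compound list

1 | 2-methylcyclohex-2-en-1-one | CC1=CCCCC1=O | starting material
2 | allyl bromide | C=CCBr | starting material
3 | dimethylaluminium (3R)-2,3-dimethylcyclohex-1-en-1-olate | CC1=C(O[Al](C)C)CCC[C@H]1C | intermediate (not isolated)
4 | lithium trimethyl[(3R)-2,3-dimethylcyclohex-1-en-1-olato]aluminate | [Li+].CC1=C(O[Al-](C)(C)C)CCC[C@H]1C | intermediate (not isolated)
5 | (2S,3R)-2,3-dimethyl-2-(prop-2-en-1-yl)cyclohexan-1-one | C=CC[C@]1(C)C(=O)CCC[C@H]1C | intermediate
6 | (5R,6S)-5,6-dimethyl-6-(prop-2-en-1-yl)cyclohex-1-en-1-yl trifluoromethanesulfonate | C=CC[C@]1(C)C(OS(=O)(=O)C(F)(F)F)=CCC[C@H]1C | intermediate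
7 | (5R,6S)-6-(3-hydroxypropyl)-5,6-dimethylcyclohex-1-en-1-yl trifluoromethanesulfonate | OCCC[C@]1(C)C(OS(=O)(=O)C(F)(F)F)=CCC[C@H]1C | intermediate
8 | propargyl alcohol | C#CCO | starting material
9 | 3-[(5R,6S)-6-(3-hydroxypropyl)-5,6-dimethylcyclohex-1-en-1-yl]prop-2-yn-1-ol | OCCC[C@]1(C)C(C#CCO)=CCC[C@H]1C | intermediate
10 | 3-[(5R,6S)-6-(3-hydroxypropyl)-5,6-dimethylcyclohex-1-en-1-yl]prop-2-ynal | OCCC[C@]1(C)C(C#CC=O)=CCC[C@H]1C | intermediate
11 | methyl 2-[bis(2,2,2-trifluoroethoxy)phosphoryl]propanoate | COC(=O)C(C)P(=O)(OCC(F)(F)F)OCC(F)(F)F | starting material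
12 | methyl (2Z)-5-[(5R,6S)-6-(3-hydroxypropyl)-5,6-dimethylcyclohex-1-en-1-yl]-2-methylpent-2-en-4-ynoate | OCCC[C@]1(C)C(C#C/C=C(/C)C(=O)OC)=CCC[C@H]1C | intermediate
13 | methyl (2Z,4Z)-5-[(5R,6S)-6-(3-hydroxypropyl)-5,6-dimethylcyclohex-1-en-1-yl]-2-methylpenta-2,4-dienoate | OCCC[C@]1(C)C(/C=C\C=C(\C)C(=O)OC)=CCC[C@H]1C | intermediate
14 | methyl (1S,5S,6R,8aS)-5-(3-hydroxypropyl)-1,5,6-trimethyl-1,5,6,7,8,8a-hexahydronaphthalene-1-carboxylate | OCCC[C@]1(C)C2=CC=C[C@](C)(C(=O)OC)[C@H]2CC[C@H]1C | intermediate
15 | methyl (1S,5S,6R,8aS)-5-(3-hydroxypropyl)-1,5,6-trimethyl-1,2,3,5,6,7,8,8a-octahydronaphthalene-1-carboxylate | OCCC[C@]1(C)C2=CCC[C@](C)(C(=O)OC)[C@H]2CC[C@H]1C | intermediate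
16 | methyl (1S,5S,6R,8aS)-1,5,6-trimethyl-5-(3-oxopropyl)-1,2,3,5,6,7,8,8a-octahydronaphthalene-1-carboxylate | O=CCC[C@]1(C)C2=CCC[C@](C)(C(=O)OC)[C@H]2CC[C@H]1C | intermediate
17 | methyl (1S,5S,6R,8aS)-5-(but-3-yn-1-yl)-1,5,6-trimethyl-1,2,3,5,6,7,8,8a-octahydronaphthalene-1-carboxylate | C#CCC[C@]1(C)C2=CCC[C@](C)(C(=O)OC)[C@H]2CC[C@H]1C | intermediate
18 | methyl (1S,5S,6R,8aS)-5-[(3E)-4-(dimethylalumanyl)-3-methylbut-3-en-1-yl]-1,5,6-trimethyl-1,2,3,5,6,7,8,8a-octahydronaphthalene-1-carboxylate | C[Al](C)/C=C(\C)CC[C@]1(C)C2=CCC[C@](C)(C(=O)OC)[C@H]2CC[C@H]1C | intermediate (not isolated)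
19 | methyl (1S,5S,6R,8aS)-5-[(3E)-5-hydroxy-3-methylpent-3-en-1-yl]-1,5,6-trimethyl-1,2,3,5,6,7,8,8a-octahydronaphthalene-1-carboxylate | OC/C=C(\C)CC[C@]1(C)C2=CCC[C@](C)(C(=O)OC)[C@H]2CC[C@H]1C | intermediate
20 | (1S,5S,6R,8aS)-5-[(3E)-5-hydroxy-3-methylpent-3-en-1-yl]-1,5,6-trimethyl-1,2,3,5,6,7,8,8a-octahydronaphthalene-1-carboxylic acid | OC/C=C(\C)CC[C@]1(C)C2=CCC[C@](C)(C(=O)O)[C@H]2CC[C@H]1C | intermediate
21 | (1S,5S,6R,8aS)-1,5,6-trimethyl-5-[(3E)-3-methyl-5-(propanoyloxy)pent-3-en-1-yl]-1,2,3,5,6,7,8,8a-octahydronaphthalene-1-carboxylic acid | CCC(=O)OC/C=C(\C)CC[C@]1(C)C2=CCC[C@](C)(C(=O)O)[C@H]2CC[C@H]1C | target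

## Step count and risks

Total step count: 14. Longest linear sequence: 14 steps, from 1 to 21.

**Step 8 (key step).**
- What may go wrong: poor torquoselectivity. The two disrotatory modes differ only in the conformational demands they place on ring B, so they may be populated almost equally and half of the material may close on the wrong face of C5. The inside ester also raises the barrier, and prolonged heating could start 1,5-hydrogen migration of H5 around the new diene.
- Fallback: it replaces substrate control by catalyst control. It sets out from 6 and comes back at 15.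
  - Triflate 6 is vinylated by Stille coupling with tributyl(vinyl)stannane (Pd(PPh3)4, LiCl, THF) to (5R,6S)-1-ethenyl-5,6-dimethyl-6-(prop-2-en-1-yl)cyclohex-1-ene F1.
  - A Diels–Alder reaction of F1 with methacrolein under a chiral oxazaborolidinium triflimide catalyst gives the 9-allyl 1(10)-octalin C18 aldehyde F2. The antipode of the catalyst and its exo preference are chosen to place the formyl group cis to H5 on the same face as the chain.
  - Pinnick oxidation (NaClO2, NaH2PO4, 2-methylbut-2-ene) gives the 9-allyl acid F3, and methylation (MeI, K2CO3, DMF) gives the 9-allyl methyl ester F4.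
  - Hydroboration of the allyl group with 9-BBN and oxidation with NaBO3·4H2O gives 15.

**Step 1.**
- What may go wrong: incomplete enantiofacial control in the copper-catalysed addition to a trisubstituted enone, and proton transfer or O-allylation when the hindered tetrasubstituted aluminate meets allyl bromide, which would lower conversion and the cis-dimethyl selectivity.
- Fallback: it sets out from 1 and comes back at 5. The aluminate 4 is generated as in step 1 and quenched with allyl chloroformate to give allyl (3R)-2,3-dimethylcyclohex-1-en-1-yl carbonate F5. Decarboxylative Tsuji allylation with Pd(PPh3)4 (zerovalent palladium) in THF then forms the enolate and the allyl electrophile as an ion pair under neutral conditions and joins C9 to C11 anti to the C8 methyl, giving 5.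

**Step 7.**
- What may go wrong: slow or incomplete reduction of an alkyne that is shielded by quaternary C9 at the metal surface, over-reduction on forcing, or Z-to-E isomerisation of the new alkene during isolation.
- Fallback: it avoids the alkyne altogether. It sets out from 7 (with 8 and 11) and comes back at 13.
  - Propargyl alcohol 8 is hydroaluminated with LiAlH4 and the vinylalanate is stannylated with Bu3SnOTf to give (Z)-3-(tributylstannyl)prop-2-en-1-ol F6.
  - MnO2 oxidation gives (Z)-3-(tributylstannyl)prop-2-enal F7.
  - Still–Gennari olefination with 11 gives methyl (2Z,4Z)-2-methyl-5-(tributylstannyl)penta-2,4-dienoate F8.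
  - Stille coupling of F8 with triflate 7 (Pd(PPh3)4, CuI, LiCl, DMF) transfers the dienyl group with retention of both geometries and gives 13.

**Step 12.**
- What may go wrong: coordination of Me3Al to the ester may slow the carbometalation, and the alkenylalane may be protonated before it adds to formaldehyde, since it is only a moderate nucleophile without alkyllithium activation.
- Fallback: it builds C13=C14 by olefination. It sets out from 16 and comes back at 19.
  - Aldehyde 16 is treated with MeMgBr (THF, −78 °C) to give the C13 secondary alcohol F9 as a mixture of epimers.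
  - Dess–Martin oxidation gives the C13 methyl ketone F10.
  - Horner–Wadsworth–Emmons reaction with triethyl phosphonoacetate (NaH, THF) gives the (13E) ethyl enoate F11 after removal of the Z isomer.
  - i-Bu2AlH (CH2Cl2, −78 °C) reduces the unhindered conjugated ethyl ester in preference to the neopentylic methyl ester and gives 19.

**Step 13.**
- What may go wrong: sluggish demethylation, because even attack at the O-methyl carbon is slowed by the crowded carboxylate leaving group, so that the temperature has to be raised to a point where the thiolate begins to attack elsewhere or the alkene begins to move.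
- Fallback: it frees the acid by a redox detour before the side chain is finished. It sets out from 17 and comes back at 20.
  - Ester 17 is reduced with LiAlH4 (THF) to the C18 primary alcohol F12.
  - Dess–Martin oxidation gives the C18 aldehyde F13, and Pinnick oxidation (NaClO2, NaH2PO4, 2-methylbut-2-ene) gives the alkynyl acid F14.
  - The carboalumination–formaldehyde sequence of step 12, run on F14 with one extra equivalent of Me3Al to take up the carboxyl proton, gives 20.

## Further compounds

F1 | step 8 | (5R,6S)-1-ethenyl-5,6-dimethyl-6-(prop-2-en-1-yl)cyclohex-1-ene | C=CC[C@]1(C)C(C=C)=CCC[C@H]1C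
F2 | step 8 | (1S,5S,6R,8aS)-1,5,6-trimethyl-5-(prop-2-en-1-yl)-1,2,3,5,6,7,8,8a-octahydronaphthalene-1-carbaldehyde | C=CC[C@]1(C)C2=CCC[C@](C)(C=O)[C@H]2CC[C@H]1C
F3 | step 8 | (1S,5S,6R,8aS)-1,5,6-trimethyl-5-(prop-2-en-1-yl)-1,2,3,5,6,7,8,8a-octahydronaphthalene-1-carboxylic acid | C=CC[C@]1(C)C2=CCC[C@](C)(C(=O)O)[C@H]2CC[C@H]1C
F4 | step 8 | methyl (1S,5S,6R,8aS)-1,5,6-trimethyl-5-(prop-2-en-1-yl)-1,2,3,5,6,7,8,8a-octahydronaphthalene-1-carboxylate | C=CC[C@]1(C)C2=CCC[C@](C)(C(=O)OC)[C@H]2CC[C@H]1C
F5 | step 1 | allyl (3R)-2,3-dimethylcyclohex-1-en-1-yl carbonate | CC1=C(OC(=O)OCC=C)CCC[C@H]1C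
F6 | step 7 | (Z)-3-(tributylstannyl)prop-2-en-1-ol | CCCC[Sn](CCCC)(CCCC)/C=C\CO
F7 | step 7 | (Z)-3-(tributylstannyl)prop-2-enal | CCCC[Sn](CCCC)(CCCC)/C=C\C=O
F8 | step 7 | methyl (2Z,4Z)-2-methyl-5-(tributylstannyl)penta-2,4-dienoate | CCCC[Sn](CCCC)(CCCC)/C=C\C=C(\C)C(=O)OC
F9 | step 12 | methyl (1S,5S,6R,8aS)-5-(3-hydroxybutyl)-1,5,6-trimethyl-1,2,3,5,6,7,8,8a-octahydronaphthalene-1-carboxylate (epimers at the carbinol carbon) | CC(O)CC[C@]1(C)C2=CCC[C@](C)(C(=O)OC)[C@H]2CC[C@H]1C
F10 | step 12 | methyl (1S,5S,6R,8aS)-1,5,6-trimethyl-5-(3-oxobutyl)-1,2,3,5,6,7,8,8a-octahydronaphthalene-1-carboxylate | CC(=O)CC[C@]1(C)C2=CCC[C@](C)(C(=O)OC)[C@H]2CC[C@H]1C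
F11 | step 12 | methyl (1S,5S,6R,8aS)-5-[(3E)-5-ethoxy-3-methyl-5-oxopent-3-en-1-yl]-1,5,6-trimethyl-1,2,3,5,6,7,8,8a-octahydronaphthalene-1-carboxylate | CCOC(=O)/C=C(\C)CC[C@]1(C)C2=CCC[C@](C)(C(=O)OC)[C@H]2CC[C@H]1C
F12 | step 13 | [(1S,5S,6R,8aS)-5-(but-3-yn-1-yl)-1,5,6-trimethyl-1,2,3,5,6,7,8,8a-octahydronaphthalen-1-yl]methanol | C#CCC[C@]1(C)C2=CCC[C@](C)(CO)[C@H]2CC[C@H]1C
F13 | step 13 | (1S,5S,6R,8aS)-5-(but-3-yn-1-yl)-1,5,6-trimethyl-1,2,3,5,6,7,8,8a-octahydronaphthalene-1-carbaldehyde | C#CCC[C@]1(C)C2=CCC[C@](C)(C=O)[C@H]2CC[C@H]1C
F14 | step 13 | (1S,5S,6R,8aS)-5-(but-3-yn-1-yl)-1,5,6-trimethyl-1,2,3,5,6,7,8,8a-octahydronaphthalene-1-carboxylic acid | C#CCC[C@]1(C)C2=CCC[C@](C)(C(=O)O)[C@H]2CC[C@H]1C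
A1 | alternative 1 | dimethyl 2-[(4E)-7-(tert-butyldimethylsilyloxy)-5-methyl-3-oxohept-4-en-1-yl]-2-[(1E,3E)-penta-1,3-dien-1-yl]propanedioate | C/C=C/C=C/C(C(=O)OC)(C(=O)OC)CCC(=O)/C=C(\C)CCO[Si](C)(C)C(C)(C)C
A2 | alternative 1 | cis-fused 1-oxo-6-octalin 4,4-dimethyl diester with C8 methyl, C9 methyl and C9 2-(tert-butyldimethylsilyloxy)ethyl (halimane numbering) | CC(C)(C)[Si](C)(C)OCC[C@]1(C)[C@H]2C(=O)CCC(C(=O)OC)(C(=O)OC)[C@H]2C=C[C@H]1C
A3 | alternative 2 | methyl 4-hydroxy-1,6-dimethyl-5-[3-(tert-butyldimethylsilyloxy)propyl]-1,2,3,4,6,7,8,8a-octahydronaphthalene-1-carboxylate (Δ9(10)-octalin C1 alcohol) | CC(C)(C)[Si](C)(C)OCCCC1=C2[C@@H](O)CC[C@](C)(C(=O)OC)[C@H]2CC[C@H]1C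
A4 | alternative 2 | 9,10-methano decalin C1 alcohol with C4 methyl and methyl ester, C8 methyl and C9 3-(tert-butyldimethylsilyloxy)propyl (halimane numbering) | CC(C)(C)[Si](C)(C)OCCC[C@]12C[C@]13[C@@H](O)CC[C@](C)(C(=O)OC)[C@H]3CC[C@H]2C
A5 | alternative 3 | (5R,6S)-1-ethenyl-5,6-dimethyl-6-(prop-2-en-1-yl)cyclohex-1-ene | C=CC[C@]1(C)C(C=C)=CCC[C@H]1C
A6 | alternative 3 | methacrolein (2-methylprop-2-enal) | CC(=C)C=O
A7 | alternative 3 | (1S,5S,6R,8aS)-1,5,6-trimethyl-5-(prop-2-en-1-yl)-1,2,3,5,6,7,8,8a-octahydronaphthalene-1-carbaldehyde | C=CC[C@]1(C)C2=CCC[C@](C)(C=O)[C@H]2CC[C@H]1C
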